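all flasks: Z 29 µM

| flask | G | remark |
|---|---|---|
| autumn | 0.025 M | run made earlier |
| dusk | 0.10 M | run made earlier |
| flask | 0.050 M |  |

- autumn (time / min: X / %): 1.50: 5.1; 5.00: 7.0; 8.00: 7.3; 12.0: 8.9; 20.0: 8.1
- dusk (time / min: X / %): 4.00: 14.5; 8.00: 15.0; 10.0: 14.8; 15.0: 13.5; 20.0: 14.3

(scatter of a reading: 1 percentage point)

- no earlier run changes the charge of Z; that part of a forecast is a guess

1. apparent order in Z when 10% of the G are converted (percent change of the rate of making X for one percent more Z charged)

**Two stalls.** X stopped early in both earlier runs, at readings near 8.10% in autumn and a higher 14.4% in dusk. I took each stall for Z dying away at a steady fractional pace.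

**The rule.** My premise was that with more Z charged to the flask, G reaches 10% conversion sooner, when more of the Z is alive. Following one used G to its fork, I wrote: order = 1 + φ(1/s − 1). Here φ is the chance that the used G became X at that moment (the selectivity), and s is the live share.

**What matters.** In the rule, the pace of dying acts through s. Taking used G as X, I let s in the flask depend on how far the X stall lies beyond 10%: a stall at the dusk reading gives an order of 3.27. No run reads G, so I set φ to 1, and the order above 1 scales with φ.

**My number.** I put the stall of the flask midway between the two readings, at 11.3%. That gave 11.2% for the live share, the fraction of Z still working when 10% of G is converted, and an order of 8.93. The forecast said 10, reading the stall as “the enzyme dying, not equilibrium”.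

**The flask.** The flask gives 1.2.

    Z → Q (k = 0.376 /min)
    2 G → D (k = 0.479 /M/min)
    G + Z → X + Z, rate k3*[G]^2.5*[Z]/(1 + ([G]/Kh3)^2.5) (0.0561 M, k = 4.09 × 10⁵ /M².5/min)

G reached 10% conversion in the flask at 0.983 min, and the live share then was 69.1%, not my 11.2%. At that moment X was being made at 0.00223 M/min, which puts φ at 53.5%, the rest of the G going to D. With these two values, the rule gives 1.24.

The data are calculated from invented constants, noise included.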